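The benzenoid ring of the naphthoquinone (C4a, C5–C8, C8a) bears acyl carbons at C4a and C6, both ortho to O5. It bears alkyl carbons at C8a and C7, both meta to O5. This is the imprint of two aryne acyl-alkylations steered by one alkoxy group, so the ring is treated as a 2-methoxy-1,4-benzdiyne. The key step builds the whole hydroxyquinone ring (C1–C4, C4a, C8a) in one flask from methyl acetoacetate and silylaryl triflate 13. Compound 13 has only an Me3Si group and a triflate where that ring will stand. The sequence is C–C insertion (C8a–C1, C4a–C4), Dieckmann closure (C2–C3), then flaviolin-type autoxidation at C1.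

Key step: step 7

Remark: the target has no stereocentre and the diaryl ketone axes are taken as freely rotating, so it is achiral and no enantiomer has to be selected; locants C1–C8a follow the naphthalene-1,4-dione numbering of the target (C1=O next to C2–OH, C4=O peri to C5–OH), primed locants refer to the 2,4-dioxygenated 6-methylphenyl ring; 1, 3, 6 and 14 are taken as catalogue chemicals.

Step 1
Reactants: 1 4-hydroxy-6-methyl-2H-pyran-2-one (triacetic acid lactone)
Product: 2 4-(benzyloxy)-6-methyl-2H-pyran-2-one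
Conditions: BnOH, PPh3, DIAD, THF, 0 °C → rt
Reagents that add atoms: benzyl alcohol, OCc1ccccc1
Why: Mitsunobu O-alkylation: the acidic vinylogous carboxylic OH of 1 is the pronucleophile and reacts at O-4, which keeps the 2-pyrone and avoids the C3-benzylation that benzyl halides and base can give; the ether later blocks O- and C3-arylation by the arynes.

Step 2
Reactants: 2 4-(benzyloxy)-6-methyl-2H-pyran-2-one; 3 2,4-dimethoxy-6-methylbenzaldehyde
Product: 4 (±)-4-(benzyloxy)-6-[2-(2,4-dimethoxy-6-methylphenyl)-2-hydroxyethyl]-2H-pyran-2-one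
Conditions: LDA, THF, −78 °C; then 3, −78 °C; AcOH quench at −78 °C
Reagents that add atoms: none
Why: Vinylogous aldol addition: LDA deprotonates the 6-methyl group of 2 to the extended dienolate, which adds through its terminal carbon to the non-enolisable aldehyde 3, the cold acidic quench forestalling retro-aldol and dehydration; the new carbinol stereocentre forms as a racemate and is erased in step 3.

Step 3
Reactants: 4 (±)-4-(benzyloxy)-6-[2-(2,4-dimethoxy-6-methylphenyl)-2-hydroxyethyl]-2H-pyran-2-one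
Product: 5 4-(benzyloxy)-6-[2-(2,4-dimethoxy-6-methylphenyl)-2-oxoethyl]-2H-pyran-2-one
Conditions: Dess–Martin periodinane (1.2 equiv), CH2Cl2, 0 °C → rt
Reagents that add atoms: none
Why: Dess–Martin oxidation of a secondary benzylic alcohol under neutral, non-dehydrating conditions, which tolerates the benzyl ether, the pyrone and the electron-rich arene and delivers the active-methylene ketone needed in step 6.

Step 4
Reactants: 6 2-methoxybenzene-1,3-diol (2-methoxyresorcinol)
Product: 7 4,6-dibromo-2-methoxybenzene-1,3-diol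
Conditions: NBS (2.0 equiv), MeCN, 0 °C
Reagents that add atoms: N-bromosuccinimide, O=C1CCC(=O)N1Br
Why: Electrophilic aromatic bromination: C4 and C6 are each ortho to one OH and para to the other whereas C5 is meta to both, so two equivalents of NBS should give only the 4,6-dibromide.

Step 5
Reactants: 7 4,6-dibromo-2-methoxybenzene-1,3-diol
Product: 10 2-methoxy-4,6-bis(trimethylsilyl)-1,3-phenylene bis(trifluoromethanesulfonate), via bis(silyl ether) 8 (not isolated), via dilithium diolate 9 (not isolated)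
Conditions: HMDS, 80 °C, volatiles removed; n-BuLi (2.2 equiv), THF, −78 °C; Tf2O (2.4 equiv), −78 → 0 °C
Reagents that add atoms: hexamethyldisilazane, C[Si](C)(C)N[Si](C)(C)C; trifluoromethanesulfonic anhydride, O=S(=O)(OS(=O)(=O)C(F)(F)F)C(F)(F)F
Why: The standard one-flask conversion of an o-bromophenol into an o-silylaryl triflate, run twice on one ring: O-silylation, Br/Li exchange, 1,3-O→C silyl shift (retro-Brook rearrangement) to diolate 9 and O-triflation, the symmetry of 7 making both sites equivalent.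

Step 6
Reactants: 5 4-(benzyloxy)-6-[2-(2,4-dimethoxy-6-methylphenyl)-2-oxoethyl]-2H-pyran-2-one; 10 2-methoxy-4,6-bis(trimethylsilyl)-1,3-phenylene bis(trifluoromethanesulfonate)
Product: 13 4-{[4-(benzyloxy)-2-oxo-2H-pyran-6-yl]methyl}-3-(2,4-dimethoxy-6-methylbenzoyl)-2-methoxy-6-(trimethylsilyl)phenyl trifluoromethanesulfonate, via aryne 11 (not isolated), via benzocyclobutenoxide 12 (not isolated)
Conditions: 10 (2 equiv, surplus recovered), CsF (1.3 equiv), MeCN, 60 °C
Reagents that add atoms: none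
Why: Aryne acyl-alkylation (C–C σ-insertion into an active-methylene ketone): fluoride releases aryne 11 from one of the two equivalent silyl/triflate pairs of 10, the enolate carbon of 5 attacks the aryne carbon remote from OMe, the aryl anion next to OMe closes intramolecularly on the ketone (the kind of acyl capture used to force tetra-ortho-substituted benzophenones) to benzocyclobutenoxide 12, and strain-driven cleavage to the pyrone-stabilised benzylic carbanion places aroyl ortho and CH2-pyrone meta to OMe, while excess 10, limiting fluoride and the stronger activation of 10 (each C–Si para to a triflate) keep the second pair in reserve.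

Step 7
Reactants: 13 4-{[4-(benzyloxy)-2-oxo-2H-pyran-6-yl]methyl}-3-(2,4-dimethoxy-6-methylbenzoyl)-2-methoxy-6-(trimethylsilyl)phenyl trifluoromethanesulfonate; 14 methyl acetoacetate
Product: 19 7-{[4-(benzyloxy)-2-oxo-2H-pyran-6-yl]methyl}-6-(2,4-dimethoxy-6-methylbenzoyl)-2-hydroxy-5-methoxynaphthalene-1,4-dione, via aryne 15 (not isolated), via benzocyclobutenoxide 16 (not isolated), via keto ester 17 (not isolated), via naphthalene-1,3-diol 18 (not isolated)
Conditions: 14 (2 equiv), KF, 18-crown-6, THF, rt; then KOt-Bu (6 equiv), 0 °C → rt, argon; then AcOH, sat. aq. NaHCO3, air, rt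
Reagents that add atoms: dioxygen (air), O=O
Why: Fluoride removes Me3Si from C8a and triflate leaves C4a to give aryne 15; the enolate of 14 (the only C–H acid that KF ionises, being more acidic than C7–H2) attacks C8a, the aryne carbon remote from the inductively withdrawing 5-OMe, and the C4a anion closes 4-exo-trig on the acetyl C=O to benzocyclobutenoxide 16, whose strain drives a retro-aldol C–C cleavage to keto ester 17 (aryne acyl-alkylation, a formal insertion into the acetyl–CH2 bond that makes C8a–C1 and C4a–C4). KOt-Bu then equilibrates the enolates and the acetyl carbon C3 attacks the ester carbon C2 (Dieckmann condensation, 6-exo-trig), which closes the six-membered ring and, after loss of methoxide and enolisation, gives naphthalene-1,3-diol 18. After neutralisation to bicarbonate pH the electron-rich diolate takes up dioxygen at C1 (ortho to O-2, para to O-4) and loses water, the non-enzymatic oxidation that turns 1,3,6,8-tetrahydroxynaphthalene into flaviolin. The closest known reaction type is the one-pot aryne acyl-alkylation/condensation/air oxidation of β-keto esters to 2-hydroxy-1,4-naphthoquinones. No lasting stereocentre is formed (the two in 16 vanish on cleavage). The step needs regiocontrol (OH at C2 next to C1, not at C3), secured by 5-OMe next to C4a, and chemoselectivity, secured by the hindered tetra-ortho-substituted diaryl ketone, by a non-nucleophilic base with the pyrone shielded as its C7 carbanion, and by admitting air only after C7 is reprotonated.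

Step 8
Reactants: 19 7-{[4-(benzyloxy)-2-oxo-2H-pyran-6-yl]methyl}-6-(2,4-dimethoxy-6-methylbenzoyl)-2-hydroxy-5-methoxynaphthalene-1,4-dione
Product: 20 6-(2,4-dihydroxy-6-methylbenzoyl)-2,5-dihydroxy-7-[(4-hydroxy-2-oxo-2H-pyran-6-yl)methyl]naphthalene-1,4-dione (target)
Conditions: BBr3 (10 equiv), pentamethylbenzene (3 equiv), CH2Cl2, −78 °C → rt; H2O
Reagents that add atoms: none
Why: Lewis-acid ether cleavage: BBr3 should cleave the two carbonyl-chelated methyl ethers (5-OMe peri to C4=O, 2'-OMe ortho to the ketone) and the benzyl vinylogous ester quickly and the unchelated 4'-OMe on warming, pentamethylbenzene traps the benzyl cation, and quinone, pyrone and diaryl ketone are inert to the reagent; no stereocentre is involved.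

Compound list
1 | 4-hydroxy-6-methyl-2H-pyran-2-one (triacetic acid lactone) | Cc1cc(O)cc(=O)o1 | starting material
2 | 4-(benzyloxy)-6-methyl-2H-pyran-2-one | Cc1cc(OCc2ccccc2)cc(=O)o1 | intermediate
3 | 2,4-dimethoxy-6-methylbenzaldehyde | COc1cc(C)c(C=O)c(OC)c1 | starting material
4 | (±)-4-(benzyloxy)-6-[2-(2,4-dimethoxy-6-methylphenyl)-2-hydroxyethyl]-2H-pyran-2-one (racemate) | COc1cc(C)c(C(O)Cc2cc(OCc3ccccc3)cc(=O)o2)c(OC)c1 | intermediate
5 | 4-(benzyloxy)-6-[2-(2,4-dimethoxy-6-methylphenyl)-2-oxoethyl]-2H-pyran-2-one | COc1cc(C)c(C(=O)Cc2cc(OCc3ccccc3)cc(=O)o2)c(OC)c1 | intermediate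
6 | 2-methoxybenzene-1,3-diol (2-methoxyresorcinol) | COc1c(O)cccc1O | starting material
7 | 4,6-dibromo-2-methoxybenzene-1,3-diol | COc1c(O)c(Br)cc(Br)c1O | intermediate
8 | 1,5-dibromo-3-methoxy-2,4-bis(trimethylsilyloxy)benzene | COc1c(O[Si](C)(C)C)c(Br)cc(Br)c1O[Si](C)(C)C | intermediate
9 | dilithium 2-methoxy-4,6-bis(trimethylsilyl)benzene-1,3-diolate | [Li+].[Li+].COc1c([O-])c([Si](C)(C)C)cc([Si](C)(C)C)c1[O-] | intermediate
10 | 2-methoxy-4,6-bis(trimethylsilyl)-1,3-phenylene bis(trifluoromethanesulfonate) | COc1c(OS(=O)(=O)C(F)(F)F)c([Si](C)(C)C)cc([Si](C)(C)C)c1OS(=O)(=O)C(F)(F)F | intermediate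
11 | 3-methoxy-4-(trifluoromethylsulfonyloxy)-5-(trimethylsilyl)benzyne | COC1=C(OS(=O)(=O)C(F)(F)F)C([Si](C)(C)C)=CC#C1 | intermediate
12 | caesium 8-[4-(benzyloxy)-2-oxo-2H-pyran-6-yl]-7-(2,4-dimethoxy-6-methylphenyl)-5-methoxy-4-(trifluoromethylsulfonyloxy)-3-(trimethylsilyl)bicyclo[4.2.0]octa-1,3,5-trien-7-olate (transient, configuration undefined) | [Cs+].COc1cc(C)c(C2([O-])C(c3cc(OCc4ccccc4)cc(=O)o3)c3cc([Si](C)(C)C)c(OS(=O)(=O)C(F)(F)F)c(OC)c32)c(OC)c1 | intermediate
13 | 4-{[4-(benzyloxy)-2-oxo-2H-pyran-6-yl]methyl}-3-(2,4-dimethoxy-6-methylbenzoyl)-2-methoxy-6-(trimethylsilyl)phenyl trifluoromethanesulfonate | COc1cc(C)c(C(=O)c2c(OC)c(OS(=O)(=O)C(F)(F)F)c([Si](C)(C)C)cc2Cc2cc(OCc3ccccc3)cc(=O)o2)c(OC)c1 | intermediate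
14 | methyl acetoacetate | CC(=O)CC(=O)OC | starting material
15 | 5-{[4-(benzyloxy)-2-oxo-2H-pyran-6-yl]methyl}-4-(2,4-dimethoxy-6-methylbenzoyl)-3-methoxybenzyne | COC1=C(C(=O)c2c(C)cc(OC)cc2OC)C(Cc2cc(OCc3ccccc3)cc(=O)o2)=CC#C1 | intermediate
16 | potassium 3-{[4-(benzyloxy)-2-oxo-2H-pyran-6-yl]methyl}-4-(2,4-dimethoxy-6-methylbenzoyl)-5-methoxy-8-(methoxycarbonyl)-7-methylbicyclo[4.2.0]octa-1,3,5-trien-7-olate (transient, configuration undefined) | [K+].COC(=O)C1c2cc(Cc3cc(OCc4ccccc4)cc(=O)o3)c(C(=O)c3c(C)cc(OC)cc3OC)c(OC)c2C1(C)[O-] | intermediate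
17 | methyl 2-[2-acetyl-5-{[4-(benzyloxy)-2-oxo-2H-pyran-6-yl]methyl}-4-(2,4-dimethoxy-6-methylbenzoyl)-3-methoxyphenyl]acetate | COC(=O)Cc1cc(Cc2cc(OCc3ccccc3)cc(=O)o2)c(C(=O)c2c(C)cc(OC)cc2OC)c(OC)c1C(C)=O | intermediate
18 | 4-(benzyloxy)-6-{[3-(2,4-dimethoxy-6-methylbenzoyl)-5,7-dihydroxy-4-methoxynaphthalen-2-yl]methyl}-2H-pyran-2-one (OH at C2 and C4 in target numbering) | COc1cc(C)c(C(=O)c2c(Cc3cc(OCc4ccccc4)cc(=O)o3)cc3cc(O)cc(O)c3c2OC)c(OC)c1 | intermediate
19 | 7-{[4-(benzyloxy)-2-oxo-2H-pyran-6-yl]methyl}-6-(2,4-dimethoxy-6-methylbenzoyl)-2-hydroxy-5-methoxynaphthalene-1,4-dione | COc1cc(C)c(C(=O)c2c(Cc3cc(OCc4ccccc4)cc(=O)o3)cc3c(c2OC)C(=O)C=C(O)C3=O)c(OC)c1 | intermediate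
20 | 6-(2,4-dihydroxy-6-methylbenzoyl)-2,5-dihydroxy-7-[(4-hydroxy-2-oxo-2H-pyran-6-yl)methyl]naphthalene-1,4-dione (achiral) | Cc1cc(O)cc(O)c1C(=O)c1c(Cc2cc(O)cc(=O)o2)cc2c(c1O)C(=O)C=C(O)C2=O | target

Total step count: 8. Longest linear sequence: 6 (steps 1, 2, 3, 6, 7, 8).

Steps most likely to fail

**Risk 1 (step 6).**
- The extended enolate of 5 is crowded and ambident.
- The aryl anion may be protonated before it closes on the doubly ortho-substituted ketone, which would give plain α-arylation. It may also add to pyrone C6.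
- The surviving silyl/triflate pair may be activated too early.

The fallback takes the pyrone out of the insertion. It sets out from 3 and 10 and comes back at 13.
- Aldehyde 3 is homologated with ethyl diazoacetate (Roskamp reaction, cat. NbCl5, CH2Cl2) to ethyl 3-(2,4-dimethoxy-6-methylphenyl)-3-oxopropanoate F1, a plain β-keto ester of the class on which aryne acyl-alkylation is established.
- Reaction of F1 with 10 and CsF in MeCN gives the ethyl arylacetate F2.
- Claisen acylation of the dianion of tert-butyl acetoacetate (NaH, then n-BuLi, THF, −78 °C) by F2 gives the tert-butyl 3,5-dioxohexanoate F3.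
- TFA and then TFAA close the 4-hydroxy-2-pyrone F4.
- Mitsunobu benzylation as in step 1 returns to 13.

**Risk 2 (step 7).**
- The Dieckmann closure may stall, because the base ionises C1–H2 and C7–H2 before the acetyl group.
- The pyrone dienolate may add to the diaryl ketone.
- Oxygenation may also touch the C7 methylene.

The fallback replaces the base and dioxygen-insertion chemistry by a cycloaddition that brings C1–C4 with all oxygens in place. It sets out from 13 and comes back at 20.
- Methyl tetronate is silylated (TBSOTf, Et3N, CH2Cl2, 0 °C) to tert-butyl[(4-methoxyfuran-2-yl)oxy]dimethylsilane F5.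
- Aryne 15, released from 13 with CsF in MeCN in the presence of excess F5, undergoes [4+2] addition. The nucleophilic furan C5 bonds to C8a and the silyloxy carbon to C4a, giving the oxygen-bridged cycloadduct F6. A stepwise addition of the desilylated dienolate leads to the same bridge.
- Desilylation opens the bridge to the 2-methoxynaphthalene-1,4-diol F7.
- Air oxidises F7 to the 2,5-dimethoxynaphthoquinone F8.
- The conditions of step 8 also cleave the quinone vinylogous methyl ester and give 20.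

**Risk 3 (step 8).**
- Cleavage of the unchelated 4'-OMe needs prolonged exposure to BBr3.
- During that time, cyclodehydration of pyrone C5 onto the diaryl ketone or C-benzylation may set in.

The fallback changes the protecting-group plan so that no unchelated methyl ether remains. It sets out from 2 (together with 10 and 14) and comes back at 20.
- Commercial 2,4-dihydroxy-6-methylbenzaldehyde is benzylated (BnBr, K2CO3, DMF) to 2,4-bis(benzyloxy)-6-methylbenzaldehyde F9.
- The operations of steps 2, 3, 6 and 7 then give in turn the aldol adduct F10, the active-methylene ketone F11, the silylaryl triflate F12 and the hydroxyquinone F13.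
- BCl3 and pentamethylbenzene (CH2Cl2, −78 → 0 °C) remove the three benzyl groups and the 5-OMe chelated to C4=O, giving 20.

Further compounds
F1 | step 6 | ethyl 3-(2,4-dimethoxy-6-methylphenyl)-3-oxopropanoate | CCOC(=O)CC(=O)c1c(C)cc(OC)cc1OC
F2 | step 6 | ethyl 2-[2-(2,4-dimethoxy-6-methylbenzoyl)-3-methoxy-4-(trifluoromethylsulfonyloxy)-5-(trimethylsilyl)phenyl]acetate | CCOC(=O)Cc1cc([Si](C)(C)C)c(OS(=O)(=O)C(F)(F)F)c(OC)c1C(=O)c1c(C)cc(OC)cc1OC
F3 | step 6 | tert-butyl 6-[2-(2,4-dimethoxy-6-methylbenzoyl)-3-methoxy-4-(trifluoromethylsulfonyloxy)-5-(trimethylsilyl)phenyl]-3,5-dioxohexanoate | CC(C)(C)OC(=O)CC(=O)CC(=O)Cc1cc([Si](C)(C)C)c(OS(=O)(=O)C(F)(F)F)c(OC)c1C(=O)c1c(C)cc(OC)cc1OC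
F4 | step 6 | 3-(2,4-dimethoxy-6-methylbenzoyl)-4-[(4-hydroxy-2-oxo-2H-pyran-6-yl)methyl]-2-methoxy-6-(trimethylsilyl)phenyl trifluoromethanesulfonate | COc1cc(C)c(C(=O)c2c(OC)c(OS(=O)(=O)C(F)(F)F)c([Si](C)(C)C)cc2Cc2cc(O)cc(=O)o2)c(OC)c1
F5 | step 7 | tert-butyl[(4-methoxyfuran-2-yl)oxy]dimethylsilane | COc1coc(O[Si](C)(C)C(C)(C)C)c1
F6 | step 7 | oxygen-bridged cycloadduct: racemic 1,4-epoxy-1,4-dihydronaphthalene with OTBS at C4, OMe at C2 and C5, aroyl at C6, pyronylmethyl at C7 | COC1=CC2(O[Si](C)(C)C(C)(C)C)OC1c1cc(Cc3cc(OCc4ccccc4)cc(=O)o3)c(C(=O)c3c(C)cc(OC)cc3OC)c(OC)c12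
F7 | step 7 | 4-(benzyloxy)-6-{[3-(2,4-dimethoxy-6-methylbenzoyl)-5,8-dihydroxy-4,7-dimethoxynaphthalen-2-yl]methyl}-2H-pyran-2-one | COc1cc(O)c2c(OC)c(C(=O)c3c(C)cc(OC)cc3OC)c(Cc3cc(OCc4ccccc4)cc(=O)o3)cc2c1O
F8 | step 7 | 7-{[4-(benzyloxy)-2-oxo-2H-pyran-6-yl]methyl}-6-(2,4-dimethoxy-6-methylbenzoyl)-2,5-dimethoxynaphthalene-1,4-dione | COC1=CC(=O)c2c(OC)c(C(=O)c3c(C)cc(OC)cc3OC)c(Cc3cc(OCc4ccccc4)cc(=O)o3)cc2C1=O
F9 | step 8 | 2,4-bis(benzyloxy)-6-methylbenzaldehyde | Cc1cc(OCc2ccccc2)cc(OCc2ccccc2)c1C=O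
F10 | step 8 | (±)-4-(benzyloxy)-6-{2-[2,4-bis(benzyloxy)-6-methylphenyl]-2-hydroxyethyl}-2H-pyran-2-one | Cc1cc(OCc2ccccc2)cc(OCc2ccccc2)c1C(O)Cc1cc(OCc2ccccc2)cc(=O)o1
F11 | step 8 | 4-(benzyloxy)-6-{2-[2,4-bis(benzyloxy)-6-methylphenyl]-2-oxoethyl}-2H-pyran-2-one | Cc1cc(OCc2ccccc2)cc(OCc2ccccc2)c1C(=O)Cc1cc(OCc2ccccc2)cc(=O)o1
F12 | step 8 | 4-{[4-(benzyloxy)-2-oxo-2H-pyran-6-yl]methyl}-3-[2,4-bis(benzyloxy)-6-methylbenzoyl]-2-methoxy-6-(trimethylsilyl)phenyl trifluoromethanesulfonate | Cc1cc(OCc2ccccc2)cc(OCc2ccccc2)c1C(=O)c1c(OC)c(OS(=O)(=O)C(F)(F)F)c([Si](C)(C)C)cc1Cc1cc(OCc2ccccc2)cc(=O)o1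
F13 | step 8 | 7-{[4-(benzyloxy)-2-oxo-2H-pyran-6-yl]methyl}-6-[2,4-bis(benzyloxy)-6-methylbenzoyl]-2-hydroxy-5-methoxynaphthalene-1,4-dione | Cc1cc(OCc2ccccc2)cc(OCc2ccccc2)c1C(=O)c1c(Cc2cc(OCc3ccccc3)cc(=O)o2)cc2c(c1OC)C(=O)C=C(O)C2=O
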